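# Penicimutamide B (24): Boc-terminated aza-Prins route

Ring A is numbered as an indolizidine: N4, C5 (lactam carbonyl, later the carbinolamine), C6 (amino-bearing quaternary carbon), C7 (ring-fusion CH), C8 (CH2), C8a (pyrrolidine CH). Ring B is the carbocycle: C6, C7, the CMe2 carbon, C2 and C3 (the later indolenine carbons) and the bridging CH2.

## Analysis of the target

Penicimutamide B (24) is hexacyclic. A 3H-indole is fused through C2 and C3 to ring B; ring B is fused at C6–C7 to ring A of an indolizidine; and a 1,3-oxazinan-2-one bridges ring B from the oxygen on C3 to the nitrogen on C6 across the single CH2, so that ring B and the carbamate form a bicyclo[3.3.1] unit. There are five stereocentres: C3 (S), C6 (S), C7 (R), C8a (R) and C5 (R). Rings A and B are trans-fused with the carbamate nitrogen axial on both, the C3–O bond is cis (1,3-diaxial) to that nitrogen, H7 and H8a are cis so that both ring-A substituents at C7 and C8a are equatorial, and the C5 hydroxyl is axial, anti to the carbamate nitrogen. The sensitive groups are the carbinolamine (it ionises to an iminium ion and has to come last), the indolenine C=N (electrophilic, hydrolysable, reducible) and the N–H carbamate. The difficulty lies in ring B: four of its six carbons are fully substituted, among them two heteroatom-bearing quaternary stereocentres (C3 and C6) beside the gem-dimethyl carbon, and their configuration has to be tied to the remote C8a. The strategy rests on the carbamate: N(C6)–C(=O)–O(C3) together with C6–CH2–C3 are exactly the six atoms that an N-Boc iminium ion (C6=N–C=O) and an α-aryl alkene (CH2=C3–Ar) bring to a formal [4+2], with the carbonyl already in place.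

## Retrosynthetic reasoning

**C5–H (24 to 23).** The carbinolamine is taken back to the lactam 23. It is the most fragile group, so its formation is the last step. C6 carries no hydrogen, so the half-reduced lactam can neither dehydrate to an enamine nor over-reduce easily. The hydroxyl should settle axial, which is the target configuration.

**Indolenine C=N and aryl–N (23 to 21).** Cutting both C–N bonds of the indolenine nitrogen leads to the aryl chloride ketone 21. The nitrogen is put on the arene only after the cationic step, because a nitrogen substituent there would either deactivate the benzylic cation or trap it. Chloride is chosen because it is inert in the earlier cross-coupling and can still be aminated later; the amino ketone 22 then condenses by itself.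

**C2 ketone (21 to 20).** The ketone is masked as the exocyclic methylene of 20. In the forward direction this second double bond keeps the neighbouring alkene nucleophilic (a ketone would switch it off) and turns the cation of the key step into an allyl cation.

**C6–CH2 and C3–O (20 to 19), the key disconnection.** Both bonds are cut at once, which opens ring B and the oxazinanone and leads to the N-Boc ketimine 19 of an α-keto lactam with a 2-aryl diene side chain. No other cut removes both quaternary stereocentres, a carbocycle and the carbamate in one operation. The forward reaction has to achieve attack by the aryl-substituted alkene terminus, one face of the iminium carbon, and capture of the cation by the Boc oxygen before the tert-butyl group or a proton is lost.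

**C6=N (19 to 17 and 18).** The imine is made from the α-keto lactam 17 and the iminophosphorane 18. A ketone at C6 also makes C7 epimerisable, so C7 need not be set by a reagent; it is set by equilibration.

**Diene sp2–sp2 bond (17 to 13 and 16).** The acid-sensitive 2-aryl diene is assembled late by cross-coupling of the vinyl bromide 13 with the vinylboronate 16, after the only strongly acidic operation of the early route. 16 comes from the ketone 14 through the triflate 15.

**Lactam N4–C5 (13 to 11 through 12).** The lactam is an aminolysis of an α-keto ester, an activated ester, by the pyrrolidine nitrogen freed from 11.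

**C7–CMe2 (11 to 10).** This bond lies between a tertiary and a quaternary carbon and is therefore made by a [3,3] shift, not by enolate alkylation. The rearrangement of the allyl vinyl ether 10 delivers in one step the C6 ketone, the quaternary carbon and the vinyl bromide handle.

**C6=C7 of the vinyl ether, and the fragments (10 to 9 and 3).** An olefination joins the phosphonate 9 and the aldehyde 3. 9 comes from the allylic alcohol 7 and the diazo compound 8; 7 comes from 4 through 5 and 6. 3 comes from the chiral-pool acid 1 through 2, which supplies C8a, the only stereocentre that is bought.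

## Alternatives that were turned down

**Alternative 1:** Here all three C–N bonds of the indolizidine nitrogen are cut, so that pyrrolidine and piperidinone close in one operation on a preformed cyclohexane. In the forward key step an (R)-selective amine transaminase with its cofactor and a sacrificial amine donor turns a side-chain ketone into a primary amine. The amine alkylates itself on a terminal chloride and then acylates on a neighbouring ester to give the tricyclic lactam A1.

- For it: the pyrrolidine stereocentre is set by a catalyst and not bought, three bonds and two rings form under very mild aqueous conditions, and nothing cationic is involved. On these points it is stronger than the chosen route.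
- Against it: the step does not touch the hard part of the target. The cyclohexane of A1 must already carry the quaternary amino ester carbon next to C7 and the gem-dimethyl group as one stereoisomer. The enzyme must accept a ketone flanked by two chains, one of them very bulky, where such enzymes prefer methyl ketones. After A1 the arene has still to be annulated onto the unmasked ketone, and the C3–O bond must be made by oxidising the resulting indole with capture by the Boc oxygen.
- Comparison: the chosen strategy takes C8a from the chiral pool and spends its key step on ring B, both quaternary centres and the carbamate, with three steps left afterwards.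

**Alternative 2:** Here the C7–C8 bond of the piperidinone is cut. In the forward key step, visible-light photoreduction of a redox-active ester with a ruthenium polypyridyl photocatalyst and a dihydropyridine reductant releases a primary radical beside the pyrrolidine. It closes 6-exo onto an alkene carbon attached to the quaternary amino acid carbon and expels a sulfonyl radical, leaving the isopropenyl lactam A2.

- For it: the conditions are neutral and tolerate the indole N–H and the carbamate, the 6-exo closure with β-fragmentation is a reliable pattern, and it needs no strong Lewis acid. On these points it is as strong or stronger.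
- Against it: the quaternary amino acid centre must be made enantiopure beforehand. C7 is formed under control of that centre, whose two large substituents differ little in size. A2 is still far from the target: ring B has to be closed by a cationic alkylation of indole C2, the indole has then to be oxidised with carbamate capture (from a methyl carbamate, which gives up its alkyl group less readily than a tert-butyl one), and the lactam reduced.
- Comparison: the chosen strategy forms ring B, the carbamate and both quaternary centres in one step at the final oxidation level of C3.

**Alternative 3:** Here the C6–C7 bond and the bond from the CMe2 carbon to indole C2 are cut. In the forward key step a silyl triflate or strong protic acid converts an indole-conjugated enecarbamate into an N-acyl ketiminium ion. A prenyl alkene attacks it to close the piperidinone, and the resulting tertiary cation alkylates indole C2 to give the pentacyclic indole A3.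

- For it: it is the shortest of the four in substrate assembly, and its endgame (oxidation of the indole with capture by the carbamate oxygen, then lactam reduction) is no longer than the chosen one. On step economy it is as strong or stronger.
- Against it: two stereocentres, C6 and C7, are created in the cascade under control of C8a alone, and C7 cannot be corrected afterwards. The enecarbamate is conjugated to the indole and is a reluctant iminium precursor, and the basic indole C3 competes for the acid. The C3–O bond depends on a late electrophilic oxidation of an electron-rich indole.
- Comparison: in the chosen strategy C7 is fixed by equilibration before the cascade, so the cascade has a single stereochemical decision, the face of C6. The C3 oxygen and its configuration come with the cascade itself, locked by the carbamate tether.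

Key step: step 13

## Assumptions

- Compounds 1, 8 and 18 are taken to be purchasable.
- 11 is formed as a mixture at the carbon that becomes C7; this centre is α to the C6 ketone and is expected to equilibrate at the stage of 13 to the cis (7R,8aR) isomer with both ring-A substituents equatorial.
- 19 is formulated as the N-Boc ketimine; if it rests as its enecarbamate tautomer (compound F6 below), the acid of step 13 returns it to the same N-Boc ketiminium ion.

## Route

Step 1
Reactants: 1 (R)-2-[1-(tert-butoxycarbonyl)pyrrolidin-2-yl]acetic acid (Boc-D-β-homoproline)
Product: 2 tert-butyl (2R)-2-(2-hydroxyethyl)pyrrolidine-1-carboxylate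
Conditions: BH3·THF, THF, 0 °C to rt; MeOH quench
Reagents that add atoms: none
Why: Borane reduces the carboxylic acid chemoselectively through the acyloxyborane and leaves the carbamate alone; the stereocentre is not involved.

Step 2
Reactants: 2 tert-butyl (2R)-2-(2-hydroxyethyl)pyrrolidine-1-carboxylate
Product: 3 tert-butyl (2R)-2-(2-oxoethyl)pyrrolidine-1-carboxylate
Conditions: Dess–Martin periodinane, NaHCO3, CH2Cl2, 0 °C to rt
Reagents that add atoms: none
Why: Dess–Martin oxidation of a primary alcohol under buffered conditions; the stereocentre is β to the new carbonyl and cannot epimerise, and the aldehyde is used at once.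

Step 3
Reactants: 4 ethyl 3-methylbut-2-enoate
Product: 6 ethyl 2-bromo-3-methylbut-2-enoate, via dibromo ester 5 (not isolated)
Conditions: Br2, CH2Cl2, 0 °C; then DBU, 0 °C to rt
Reagents that add atoms: bromine, BrBr
Why: Bromine addition to the enoate followed by dehydrobromination; the base removes the acidic α-hydrogen and the tertiary β-bromide leaves, which gives the conjugated α-bromo enoate.

Step 4
Reactants: 6 ethyl 2-bromo-3-methylbut-2-enoate
Product: 7 2-bromo-3-methylbut-2-en-1-ol
Conditions: i-Bu2AlH (2.2 equiv), CH2Cl2, −78 to 0 °C; aq. potassium sodium tartrate
Reagents that add atoms: none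
Why: 1,2-Reduction of the conjugated ester to the allylic alcohol; the vinyl bromide is inert to the aluminium hydride at low temperature.

Step 5
Reactants: 7 2-bromo-3-methylbut-2-en-1-ol; 8 ethyl 2-diazo-2-(diethoxyphosphoryl)acetate
Product: 9 ethyl 2-[(2-bromo-3-methylbut-2-en-1-yl)oxy]-2-(diethoxyphosphoryl)acetate
Conditions: Rh2(OAc)4 (1 mol%), PhMe, 80 °C, slow addition of 8
Reagents that add atoms: none
Why: Rhodium carbenoid O–H insertion: the alcohol oxygen adds to the electrophilic carbenoid and a proton shift follows. The tetrasubstituted, bromine-bearing alkene is too hindered and electron-poor for cyclopropanation.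

Step 6
Reactants: 9 ethyl 2-[(2-bromo-3-methylbut-2-en-1-yl)oxy]-2-(diethoxyphosphoryl)acetate; 3 tert-butyl (2R)-2-(2-oxoethyl)pyrrolidine-1-carboxylate
Product: 10 ethyl 2-[(2-bromo-3-methylbut-2-en-1-yl)oxy]-4-[(2R)-1-(tert-butoxycarbonyl)pyrrolidin-2-yl]but-2-enoate (E/Z mixture)
Conditions: LiN(SiMe3)2, THF, −78 °C; then 3, −78 °C to rt
Reagents that add atoms: none
Why: Horner–Wadsworth–Emmons olefination of an unhindered aldehyde with an α-alkoxy phosphonoacetate gives the 2-alkoxycarbonyl allyl vinyl ether. The alkene geometry is immaterial because both isomers rearrange to the same constitution in step 7.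

Step 7
Reactants: 10 ethyl 2-[(2-bromo-3-methylbut-2-en-1-yl)oxy]-4-[(2R)-1-(tert-butoxycarbonyl)pyrrolidin-2-yl]but-2-enoate
Product: 11 ethyl 5-bromo-3-{[(2R)-1-(tert-butoxycarbonyl)pyrrolidin-2-yl]methyl}-4,4-dimethyl-2-oxohex-5-enoate (both epimers at C3 of the chain)
Conditions: PhMe, 110 °C (sealed tube)
Reagents that add atoms: none
Why: Gosteli–Claisen rearrangement, the [3,3] shift of an allyl vinyl ether accelerated by the 2-alkoxycarbonyl group. It forms the congested bond between the later C7 and the CMe2 carbon and releases the α-keto ester and the 1,1-disubstituted vinyl bromide. The new stereocentre is not controlled here and is corrected in step 8.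

Step 8
Reactants: 11 ethyl 5-bromo-3-{[(2R)-1-(tert-butoxycarbonyl)pyrrolidin-2-yl]methyl}-4,4-dimethyl-2-oxohex-5-enoate
Product: 13 (7R,8aR)-7-(3-bromo-2-methylbut-3-en-2-yl)hexahydroindolizine-5,6-dione, via amino keto ester 12 (not isolated)
Conditions: CF3CO2H, CH2Cl2, 0 °C to rt; concentrate; Et3N, MeCN, rt to 40 °C
Reagents that add atoms: none
Why: Acidolysis of the Boc group, then aminolysis of the activated α-keto ester by the pyrrolidine nitrogen closes the six-membered lactam. Et3N equilibrates C7 through the enol of the α-keto lactam, and the cis isomer with the side chain and the pyrrolidine carbon both equatorial on ring A is expected to dominate.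

Step 9
Reactants: 14 1-(2-chlorophenyl)ethanone
Product: 15 1-(2-chlorophenyl)ethenyl trifluoromethanesulfonate
Conditions: KN(SiMe3)2, THF, −78 °C; PhNTf2, −78 to 0 °C
Reagents that add atoms: N-phenylbis(trifluoromethanesulfonimide), FC(F)(F)S(=O)(=O)N(c1ccccc1)S(=O)(=O)C(F)(F)F
Why: O-Triflation of the potassium enolate of a methyl ketone, which has only one enolisable side; low temperature avoids elimination to the alkyne.

Step 10
Reactants: 15 1-(2-chlorophenyl)ethenyl trifluoromethanesulfonate
Product: 16 2-[1-(2-chlorophenyl)ethenyl]-4,4,5,5-tetramethyl-1,3,2-dioxaborolane
Conditions: PdCl2(PPh3)2 (3 mol%), PPh3, KOPh, B2pin2, PhMe, 50 °C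
Reagents that add atoms: bis(pinacolato)diboron, CC1(C)OB(OC1(C)C)B1OC(C)(C)C(C)(C)O1
Why: Miyaura borylation of a vinyl triflate; with triphenylphosphine as ligand the aryl chloride does not undergo oxidative addition.

Step 11
Reactants: 13 (7R,8aR)-7-(3-bromo-2-methylbut-3-en-2-yl)hexahydroindolizine-5,6-dione; 16 2-[1-(2-chlorophenyl)ethenyl]-4,4,5,5-tetramethyl-1,3,2-dioxaborolane
Product: 17 (7R,8aR)-7-[4-(2-chlorophenyl)-2-methyl-3-methylidenepent-4-en-2-yl]hexahydroindolizine-5,6-dione
Conditions: Pd(PPh3)4 (5 mol%), K3PO4, 1,4-dioxane/H2O (degassed), 70 °C
Reagents that add atoms: none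
Why: Suzuki–Miyaura coupling of a vinyl bromide with a vinylboronate builds the 2,3-disubstituted diene; the triphenylphosphine-ligated zerovalent palladium inserts into the C–Br bond and leaves the aryl chloride. C7 stays under thermodynamic control in the basic medium.

Step 12
Reactants: 17 (7R,8aR)-7-[4-(2-chlorophenyl)-2-methyl-3-methylidenepent-4-en-2-yl]hexahydroindolizine-5,6-dione; 18 tert-butyl N-(triphenyl-λ5-phosphanylidene)carbamate
Product: 19 tert-butyl N-[(7R,8aR)-7-[4-(2-chlorophenyl)-2-methyl-3-methylidenepent-4-en-2-yl]-5-oxohexahydroindolizin-6-ylidene]carbamate (N-Boc ketimine)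
Conditions: PhMe, 90 °C
Reagents that add atoms: none
Why: Aza-Wittig reaction of the iminophosphorane with the ketone, which is activated by the neighbouring lactam carbonyl, as with other 1,2-dicarbonyl compounds; the lactam carbonyl does not react, and the P=O bond drives the reaction.

Step 13
Reactants: 19 N-Boc ketimine
Product: 20 bridged carbamate lactam: ring B (C6, C7, CMe2, C(=CH2), C3, CH2) trans-fused to the indolizidin-5-one at C6–C7, C3 bearing the 2-chlorophenyl group and the carbamate oxygen, C6 the carbamate NH (C3 R, C6 S, C7 R, C8a R)
Conditions: BF3·OEt2 (2 equiv), CH2Cl2 (0.01 M), −78 to −20 °C; aq. NaHCO3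
Reagents that add atoms: none
Why: BF3 binds the N-Boc imine and generates the N-Boc ketiminium ion, which the adjacent lactam carbonyl makes strongly electrophilic. The terminal CH2 of the aryl-substituted alkene attacks the iminium carbon in a chair-like 6-endo-trig closure (with respect to the alkene) that forms ring B and leaves an allyl cation stabilised by the aryl group and the second methylene; attack through the other methylene would be a strained 5-endo closure to a poorer cation. The Boc carbonyl oxygen, held axial on the new quaternary carbon, then captures the benzylic terminus in a 6-exo closure of the oxazinanone and the tert-butyl group leaves as isobutene; the closest known chemistry is the Boc-terminated aza-Prins or formal [4+2] reaction of N-Boc iminium ions with α-aryl alkenes to 1,3-oxazinan-2-ones. At C6 the controlling element is ring A: its substituents at C7 and C8a are both equatorial, and the alkene is expected to enter along the equatorial trajectory, anti to the C7–C8 bond, through a trans-decalin-like chair–chair transition state. In that transition state the carbamate nitrogen turns axial, perpendicular to the lactam carbonyl and away from the in-plane quaternary carbon of the tether, which gives the trans ring fusion. At C3 the N–C(=O)–O bridge can span the 1,3-positions of ring B only on the nitrogen face, so the new C–O bond is necessarily cis to nitrogen. The step therefore needs the correct face of the iminium ion, secured by the chair closure, and capture before proton loss; an alkene formed by proton loss would be re-protonated by the acid to the same benzylic cation.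

Step 14
Reactants: 20 bridged carbamate lactam with exocyclic methylene
Product: 21 bridged carbamate lactam with the C2 ketone in place of the methylene (C3 S, C6 S, C7 R, C8a R)
Conditions: O3, CH2Cl2/MeOH, −78 °C; then Me2S, −78 °C to rt
Reagents that add atoms: ozone, [O-][O+]=O
Why: Ozonolysis of the only alkene with reductive work-up; the chloroarene, lactam and carbamate are inert to ozone at −78 °C, and the resulting ketone has no α-hydrogen.

Step 15
Reactants: 21 bridged carbamate lactam with C2 ketone and 2-chlorophenyl group
Product: 23 indolenine lactam (5-oxo precursor of the target; C3 S, C6 S, C7 R, C8a R), via aminophenyl ketone 22 (not isolated)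
Conditions: Pd[P(o-tolyl)3]2 (2 mol%), (R)-1-[(SP)-2-(dicyclohexylphosphino)ferrocenyl]ethyldi-tert-butylphosphine (2 mol%), NH3 (0.5 M in 1,4-dioxane, 5 equiv), NaOtBu (2.2 equiv), 80 °C; then AcOH, 50 °C
Reagents that add atoms: ammonia, N
Why: Palladium-catalysed monoarylation of ammonia with a bulky bisphosphine made for hindered aryl chlorides; ammonia is preferred to a silylamide because the chloride sits next to a quaternary ortho substituent. The aniline 22 condenses at once with the ketone held beside it in a five-membered ring closure, and no stereocentre is touched.

Step 16
Reactants: 23 indolenine lactam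
Product: 24 penicimutamide B
Conditions: Cp2Zr(H)Cl (3 equiv), THF, 0 °C to rt; aq. NaHCO3
Reagents that add atoms: none
Why: Hydrozirconation of the tertiary lactam carbonyl stops at the carbinolamine oxidation level. One equivalent is spent on the carbamate N–H, and the carbamate carbonyl and the hindered indolenine C=N are expected to be left. The C5 hydroxyl should end axial, anti to the carbamate nitrogen (5R), because the carbinolamine can equilibrate through its iminium ion and the axial position is favoured by the lone pair on N4.

## Compound list

1 | (R)-2-[1-(tert-butoxycarbonyl)pyrrolidin-2-yl]acetic acid (Boc-D-β-homoproline) | OC(=O)C[C@H]1CCCN1C(=O)OC(C)(C)C | starting material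
2 | tert-butyl (2R)-2-(2-hydroxyethyl)pyrrolidine-1-carboxylate | OCC[C@H]1CCCN1C(=O)OC(C)(C)C | intermediate
3 | tert-butyl (2R)-2-(2-oxoethyl)pyrrolidine-1-carboxylate | O=CC[C@H]1CCCN1C(=O)OC(C)(C)C | intermediate
4 | ethyl 3-methylbut-2-enoate | CCOC(=O)C=C(C)C | starting material
5 | ethyl 2,3-dibromo-3-methylbutanoate (racemic, not isolated) | CCOC(=O)C(Br)C(C)(C)Br | intermediate
6 | ethyl 2-bromo-3-methylbut-2-enoate | CCOC(=O)C(Br)=C(C)C | intermediate
7 | 2-bromo-3-methylbut-2-en-1-ol | OCC(Br)=C(C)C | intermediate
8 | ethyl 2-diazo-2-(diethoxyphosphoryl)acetate | CCOC(=O)C(=[N+]=[N-])P(=O)(OCC)OCC | starting material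
9 | ethyl 2-[(2-bromo-3-methylbut-2-en-1-yl)oxy]-2-(diethoxyphosphoryl)acetate (racemic) | CCOC(=O)C(OCC(Br)=C(C)C)P(=O)(OCC)OCC | intermediate
10 | ethyl 2-[(2-bromo-3-methylbut-2-en-1-yl)oxy]-4-[(2R)-1-(tert-butoxycarbonyl)pyrrolidin-2-yl]but-2-enoate (E/Z mixture) | CCOC(=O)C(OCC(Br)=C(C)C)=CC[C@H]1CCCN1C(=O)OC(C)(C)C | intermediate
11 | ethyl 5-bromo-3-{[(2R)-1-(tert-butoxycarbonyl)pyrrolidin-2-yl]methyl}-4,4-dimethyl-2-oxohex-5-enoate (both epimers at C3 of the chain) | CCOC(=O)C(=O)C(C[C@H]1CCCN1C(=O)OC(C)(C)C)C(C)(C)C(Br)=C | intermediate
12 | ethyl 5-bromo-4,4-dimethyl-2-oxo-3-{[(2R)-pyrrolidin-2-yl]methyl}hex-5-enoate (formed as its trifluoroacetate salt, not isolated) | CCOC(=O)C(=O)C(C[C@H]1CCCN1)C(C)(C)C(Br)=C | intermediate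
13 | (7R,8aR)-7-(3-bromo-2-methylbut-3-en-2-yl)hexahydroindolizine-5,6-dione | O=C1C(=O)N2CCC[C@@H]2C[C@@H]1C(C)(C)C(Br)=C | intermediate
14 | 1-(2-chlorophenyl)ethanone | CC(=O)c1ccccc1Cl | starting material
15 | 1-(2-chlorophenyl)ethenyl trifluoromethanesulfonate | C=C(OS(=O)(=O)C(F)(F)F)c1ccccc1Cl | intermediate
16 | 2-[1-(2-chlorophenyl)ethenyl]-4,4,5,5-tetramethyl-1,3,2-dioxaborolane | C=C(B1OC(C)(C)C(C)(C)O1)c1ccccc1Cl | intermediate
17 | (7R,8aR)-7-[4-(2-chlorophenyl)-2-methyl-3-methylidenepent-4-en-2-yl]hexahydroindolizine-5,6-dione | O=C1C(=O)N2CCC[C@@H]2C[C@@H]1C(C)(C)C(=C)C(=C)c1ccccc1Cl | intermediate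
18 | tert-butyl N-(triphenyl-λ5-phosphanylidene)carbamate | CC(C)(C)OC(=O)N=P(c1ccccc1)(c1ccccc1)c1ccccc1 | starting material
19 | tert-butyl N-[(7R,8aR)-7-[4-(2-chlorophenyl)-2-methyl-3-methylidenepent-4-en-2-yl]-5-oxohexahydroindolizin-6-ylidene]carbamate (N-Boc ketimine, precursor of the key step) | CC(C)(C)OC(=O)N=C1C(=O)N2CCC[C@@H]2C[C@@H]1C(C)(C)C(=C)C(=C)c1ccccc1Cl | intermediate
20 | bridged carbamate lactam with exocyclic methylene and 2-chlorophenyl group; rings A and B trans-fused, carbamate N and O cis-diaxial on ring B (C3 R, C6 S, C7 R, C8a R) | CC1(C)C(=C)[C@@]2(c3ccccc3Cl)C[C@]3(NC(=O)O2)[C@@H]1C[C@H]1CCCN1C3=O | intermediate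
21 | bridged carbamate lactam with C2 ketone and 2-chlorophenyl group (C3 S, C6 S, C7 R, C8a R) | CC1(C)C(=O)[C@@]2(c3ccccc3Cl)C[C@]3(NC(=O)O2)[C@@H]1C[C@H]1CCCN1C3=O | intermediate
22 | bridged carbamate lactam with C2 ketone and 2-aminophenyl group (not isolated; C3 S, C6 S, C7 R, C8a R) | CC1(C)C(=O)[C@@]2(c3ccccc3N)C[C@]3(NC(=O)O2)[C@@H]1C[C@H]1CCCN1C3=O | intermediate
23 | indolenine lactam, the 5-oxo precursor of the target (C3 S, C6 S, C7 R, C8a R) | CC1(C)C2=Nc3ccccc3[C@@]23C[C@]2(NC(=O)O3)[C@@H]1C[C@H]1CCCN1C2=O | intermediate
24 | penicimutamide B (C3 S, C5 R, C6 S, C7 R, C8a R) | CC1(C)C2=Nc3ccccc3[C@@]23C[C@]2(NC(=O)O3)[C@@H]1C[C@H]1CCCN1[C@@H]2O | target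

## Step count and least certain steps

Total step count: 16. Longest linear sequence: 12 steps (steps 3 to 8 and 11 to 16, counted from 4).

**Step 13 (key step).** The most likely failure is that the BF3-bound carbamate loses its tert-butyl group before the carbamate oxygen has closed the ring, so that the cation ends by proton loss or by oligomerisation of the diene. This is plausible because Boc groups are cleaved by the same Lewis acid and 2-aryl dienes polymerise cationically. A second concern is attack on the other face of the iminium ion, which would give the cis-fused isomer; the argument for the trans closure rests on the chair model and is not backed by a directing group.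
Fallback for the first failure: set out from 17 and condense it with methyl N-(triphenyl-λ5-phosphanylidene)carbamate to the N-methoxycarbonyl ketimine F1. Cyclise F1 with the same acid to the 2-methoxy-5,6-dihydro-4H-1,3-oxazine F2, a cyclic imidate that cannot fragment and is the classical product of polar [4+2] addition of N-acyliminium ions to alkenes. Cleave the O-methyl group with NaI and Me3SiCl in MeCN, which returns to the route at 20. This fallback does not change the facial question.

**Step 15.** The most likely failure is a stalled coupling: ammonia binds palladium in competition with the phosphine, and oxidative addition and C–N bond formation are slow beside the quaternary ortho carbon, so hydrodechlorination can take over. The alkoxide base may also open the carbamate.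
Fallback: set out from 21 and couple it with benzophenone imine under a weaker base (Pd2(dba)3, 2-dicyclohexylphosphino-2',4',6'-triisopropylbiphenyl, Cs2CO3, PhMe, 100 °C) to the N-aryl diphenylmethanimine F3. Hydrolyse F3 with aqueous HCl in THF; the freed aniline closes onto the ketone and the route is rejoined at 23.

**Step 16.** The most likely failure is no reaction or reaction at the wrong group. The lactam carbonyl sits on a quaternary carbon under the axial carbamate and may not be reached by the bulky zirconocene hydride, and forcing the reaction exposes the indolenine C=N to reduction.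
Fallback: set out from 23 and use catalytic hydrosilylation of the tertiary lactam with IrCl(CO)(PPh3)2 and 1,1,3,3-tetramethyldisiloxane in PhMe. This gives the O-silyl hemiaminal F4, which cannot collapse to an enamine because C6 has no hydrogen; hydrolysis with aqueous NaHCO3 gives 24.

**Step 12.** The most likely failure is incomplete condensation. The ketone is flanked by a tertiary carbon that bears a quaternary one, its enol form does not react, and long heating invites thermal reactions of the diene.
Fallback: set out from 17 and convert it with KN(SiMe3)2 and PhNTf2 into the enol triflate F5. Couple F5 with tert-butyl carbamate (Pd2(dba)3, Xantphos, Cs2CO3, 1,4-dioxane, 80 °C) to the enecarbamate F6, the tautomer of 19. F6 is taken as such into step 13 and rejoins the route at 20.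

**Step 11.** The most likely failure is base-mediated degradation of the enolisable α-keto lactam (oxidation or self-condensation of its enolate) together with protodeboronation of the hindered α-aryl vinylboronate.
Fallback: set out from 15 and make tributyl[1-(2-chlorophenyl)ethenyl]stannane F7 with (Bu3Sn)2, Pd(PPh3)4 and LiCl. Couple F7 with 13 without base in a Stille reaction (Pd(PPh3)4, CuI, DMF, 60 °C), which returns to the route at 17.

## Further compounds

F1 | step 13 | methyl N-[(7R,8aR)-7-[4-(2-chlorophenyl)-2-methyl-3-methylidenepent-4-en-2-yl]-5-oxohexahydroindolizin-6-ylidene]carbamate | COC(=O)N=C1C(=O)N2CCC[C@@H]2C[C@@H]1C(C)(C)C(=C)C(=C)c1ccccc1Cl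
F2 | step 13 | cyclic imidate corresponding to 20, with a 2-methoxy-5,6-dihydro-4H-1,3-oxazine in place of the oxazinanone | CC1(C)C(=C)[C@@]2(c3ccccc3Cl)C[C@]3(N=C(OC)O2)[C@@H]1C[C@H]1CCCN1C3=O
F3 | step 15 | N-aryl diphenylmethanimine corresponding to 21, with N=CPh2 in place of chlorine | CC1(C)C(=O)[C@@]2(c3ccccc3N=C(c3ccccc3)c3ccccc3)C[C@]3(NC(=O)O2)[C@@H]1C[C@H]1CCCN1C3=O
F4 | step 16 | O-(1,1,3,3-tetramethyldisiloxanyl) ether of penicimutamide B at the C5 carbinolamine | CC1(C)C2=Nc3ccccc3[C@@]23C[C@]2(NC(=O)O3)[C@@H]1C[C@H]1CCCN1[C@@H]2O[Si](C)(C)O[SiH](C)C
F5 | step 12 | (8aR)-7-[4-(2-chlorophenyl)-2-methyl-3-methylidenepent-4-en-2-yl]-5-oxo-1,2,3,5,8,8a-hexahydroindolizin-6-yl trifluoromethanesulfonate | O=C1N2CCC[C@@H]2CC(C(C)(C)C(=C)C(=C)c2ccccc2Cl)=C1OS(=O)(=O)C(F)(F)F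
F6 | step 12 | tert-butyl N-[(8aR)-7-[4-(2-chlorophenyl)-2-methyl-3-methylidenepent-4-en-2-yl]-5-oxo-1,2,3,5,8,8a-hexahydroindolizin-6-yl]carbamate (enecarbamate tautomer of 19) | CC(C)(C)OC(=O)NC1=C(C(C)(C)C(=C)C(=C)c2ccccc2Cl)C[C@H]2CCCN2C1=O
F7 | step 11 | tributyl[1-(2-chlorophenyl)ethenyl]stannane | CCCC[Sn](CCCC)(CCCC)C(=C)c1ccccc1Cl
A1 | alternative 1 | tricyclic indolizidinone with NHBoc group and ketal-masked ring-B ketone | CC1(C)C2(OCCO2)CC[C@]2(NC(=O)OC(C)(C)C)[C@@H]1C[C@H]1CCCN1C2=O
A2 | alternative 2 | isopropenyl indolizidinone bearing the indol-3-ylmethyl arm and a methyl carbamate | COC(=O)N[C@@]1(Cc2c[nH]c3ccccc23)[C@@H](C(C)=C)C[C@H]2CCCN2C1=O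
A3 | alternative 3 | pentacyclic indole lactam with benzyl carbamate | CC1(C)c2[nH]c3ccccc3c2C[C@]2(NC(=O)OCc3ccccc3)[C@@H]1C[C@H]1CCCN1C2=O
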